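**Retrosynthetic overview**

1. Psidial A ⇐ dihydroxychroman 34 (two Vilsmeier–Haack formylations) ⇐ chromanone 30 (phenyl by organocerium addition, H‑1′ by ionic hydrogenation).
2. Feature used: in the pyran ring the ether oxygen on quaternary C4 and the benzylic carbon C1′ (on C5) sit on neighbouring carbons of the 1,3,5‑trioxygenated arene. This is the pattern left when a C4 alkoxide adds to a 3,5‑dialkoxyaryne and the aryl anion next to the alkoxy group acylates on a C5 ester.
3. Key disconnection: 30 ⇐ nine‑membered β‑hydroxy ester 20 + aryne precursor 26 (O–aryl and aryl–C1′ bonds, pyranone ring).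
4. 20 ⇐ SmI2 Reformatsky closure of C4–C5 in bromo keto ester 18 ⇐ trans‑cyclobutane from the enantioselective cyclohexenone/isobutene [2+2] adduct 3 (sets C1), ring cleavage, Negishi acylation, epimerisation (sets C9).
5. Ring order: cyclobutane, nine‑membered ring, pyranone (the arene arrives with the aryne).

Key step: step 16

Remark (numbering): cyclobutane = C1, C9, C10, C11 (C11 = CMe2, bonded to C1); nine‑membered ring = C1–C9; C4 = carbinol carbon, C5 = its CH neighbour, C8 = methylidene carbon; C1′ = benzylic carbon. The target is (1S,4S,5R,9R,1′R), the cyclobutane being antipodal to that of natural (−)‑β‑caryophyllene, so the skeleton is built de novo.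

Remark (protecting groups): the two phenol oxygens are carried as methoxymethyl (MOM) ethers instead of methyl ethers. They come off in dilute acid, and the free phloroglucinol‑type ring is then formylated twice at room temperature, conditions that should spare the C8 methylidene and the tertiary aryl ether.

Remark (catalyst): the antipode of the oxazaborolidine is taken that gives the (6S) photoadduct; both antipodes are equally accessible.

**Route**

Step 1
Reactants: 1 cyclohex-2-en-1-one; 2 isobutene
Product: 3 (1S,6S)-7,7-dimethylbicyclo[4.2.0]octan-2-one (cis-fused)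
Conditions: AlBr3-activated chiral oxazaborolidine (B-(2,4,6-trifluorophenyl), diarylprolinol-derived, 50 mol%), excess 2, CH2Cl2, −75 °C, hν (366 nm); then basic Al2O3, rt
Reagents that add atoms: none
Why: Enantioselective Lewis‑acid‑catalysed enone–alkene [2+2] photocycloaddition: only the enone bound to the chiral Lewis acid absorbs at 366 nm and one of its faces is shielded, so the β‑carbon (future C1, bonded to CMe2 in the head‑to‑tail adduct) is set as S, while the α‑carbon is equilibrated to the cis ring fusion on Al2O3 and is reset in step 7.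

Step 2
Reactants: 3
Product: 5 [(1S,6S)-7,7-dimethylbicyclo[4.2.0]oct-2-en-2-yl]oxy(trimethyl)silane, via lithium enolate 4 (not isolated)
Conditions: LDA, THF, −78 °C; TMSCl, −78 °C → rt
Reagents that add atoms: chlorotrimethylsilane, C[Si](C)(C)Cl
Why: Kinetic enolisation takes the α′‑CH2 proton, not the hindered cyclobutane methine, and O‑silylation gives the silyl enol ether that marks the C2–C3 bond for cleavage.

Step 3
Reactants: 5
Product: 7 (1S,2S)-3,3-dimethyl-2-(3-oxopropyl)cyclobutane-1-carboxylic acid, via silyloxy ozonide 6 (not isolated)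
Conditions: O3, CH2Cl2, −78 °C; then Me2S, −78 °C → rt; aqueous work-up
Reagents that add atoms: ozone, [O-][O+]=O
Why: Ozonolysis of a silyl enol ether cleaves the six‑membered ring into a carboxylic acid (future C8) and an aldehyde (future C4) at different oxidation levels, leaving both cyclobutane stereocentres untouched.

Step 4
Reactants: 7
Product: 8 (1S,2S)-2-(but-3-en-1-yl)-3,3-dimethylcyclobutane-1-carboxylic acid
Conditions: Ph3PCH3Br (2.6 equiv), NaHMDS (2.5 equiv), THF, 0 °C → rt
Reagents that add atoms: methyltriphenylphosphonium bromide, C[P+](c1ccccc1)(c1ccccc1)c1ccccc1.[Br-]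
Why: Wittig methylenation of the aldehyde in the presence of the carboxylate gives a vinyl group that serves as a masked C4 methyl ketone and survives the later ketone chemistry at C8.

Step 5
Reactants: 9 methyl 4-bromobutanoate
Product: 10 (4-methoxy-4-oxobutyl)zinc bromide (THF solution)
Conditions: Zn dust (activated with BrCH2CH2Br and TMSCl), LiCl, THF, 40 °C
Reagents that add atoms: zinc, [Zn]
Why: LiCl‑promoted insertion of zinc into a primary alkyl bromide gives an alkylzinc halide that tolerates its own ester and supplies C5–C7 with the ester carbon.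

Step 6
Reactants: 8; 10
Product: 12 methyl 5-[(1S,2S)-2-(but-3-en-1-yl)-3,3-dimethylcyclobutyl]-5-oxopentanoate, via acid chloride 11 (not isolated)
Conditions: (COCl)2, DMF (cat.), CH2Cl2, 0 °C → rt, evaporate; then 10, Pd(PPh3)4 (4 mol%), THF, 0 °C → rt
Reagents that add atoms: none
Why: Negishi acylation of the acid chloride with the alkylzinc reagent forms the C7–C8 bond and the C8 ketone without touching the ester or the terminal alkene.

Step 7
Reactants: 12
Product: 13 methyl 5-[(1R,2S)-2-(but-3-en-1-yl)-3,3-dimethylcyclobutyl]-5-oxopentanoate (trans)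
Conditions: NaOMe (0.3 equiv), MeOH, rt
Reagents that add atoms: none
Why: Base‑mediated epimerisation under thermodynamic control: reversible enolisation at C9, the only stereocentre α to the ketone, should drain the cis isomer into the less strained trans‑1,2‑disubstituted cyclobutane and so set C9 as R.

Step 8
Reactants: 13
Product: 14 methyl 5-[(1R,2S)-2-(but-3-en-1-yl)-3,3-dimethylcyclobutyl]hex-5-enoate
Conditions: Ph3PCH3Br (2.0 equiv), NaHMDS (1.9 equiv), THF, 0 → 50 °C
Reagents that add atoms: methyltriphenylphosphonium bromide, C[P+](c1ccccc1)(c1ccccc1)c1ccccc1.[Br-]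
Why: Wittig methylenation of the cyclobutyl ketone installs the C8 methylidene; the methyl ester does not react with the ylide and C9 is already at its thermodynamic configuration.

Step 9
Reactants: 14
Product: 17 methyl 2-bromo-5-[(1R,2S)-2-(but-3-en-1-yl)-3,3-dimethylcyclobutyl]hex-5-enoate (both C2 epimers), via lithium ester enolate 15 (not isolated), via silyl ketene acetal 16 (not isolated)
Conditions: LDA, THF, −78 °C; TMSCl, −78 °C; then NBS, −78 → 0 °C
Reagents that add atoms: N-bromosuccinimide, O=C1CCC(=O)N1Br
Why: Bromination of the silyl ketene acetal with NBS puts the halogen on C5 before any ketone is present; the unactivated alkenes do not react at low temperature and the C5 epimers converge in step 11.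

Step 10
Reactants: 17
Product: 18 methyl 2-bromo-5-[(1R,2S)-3,3-dimethyl-2-(3-oxobutyl)cyclobutyl]hex-5-enoate (both C2 epimers)
Conditions: PdCl2 (10 mol%), Cu(OAc)2 (20 mol%), O2 (1 atm), DMA/H2O 7:1, rt
Reagents that add atoms: water, O
Why: Wacker oxidation converts the monosubstituted alkene into the C4 methyl ketone and leaves the 1,1‑disubstituted C8 alkene alone; the low‑chloride copper acetate variant is chosen to limit halide exchange at the α‑bromo ester.

Step 11
Reactants: 18
Product: 20 methyl (1S,4S,5S,9R)-4-hydroxy-4,11,11-trimethyl-8-methylidenebicyclo[7.2.0]undecane-5-carboxylate, via samarium enolate 19 (not isolated)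
Conditions: SmI2 (2.5 equiv), THF, −78 °C, slow addition of 18 (final 3 mM), −78 → −20 °C; pH 7 buffer
Reagents that add atoms: none
Why: Samarium Reformatsky reaction: SmI2 reduces the α‑bromo ester faster than the ketone and the trivalent samarium enolate is held to the ketone oxygen in a chair‑like six‑membered chelate that templates the nine‑membered ring, the tether taking the two equatorial sites so that C3 and C6 come out trans (C4 methyl anti to H‑5); the trans‑cyclobutane is expected to steer closure to the (4S,5S) face, a preference that is not secured and is treated under the risks.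

Step 12
Reactants: 21 phloroglucinol
Product: 22 3,5-bis(methoxymethoxy)phenol
Conditions: MOMCl (2.1 equiv), iPr2NEt (2.5 equiv), DMF, 0 °C → rt; chromatography
Reagents that add atoms: chloromethyl methyl ether, COCCl
Why: O‑Alkylation of the symmetric triol with two equivalents of the α‑chloro ether gives the bis‑ether as the main component of a statistical mixture, separable from mono‑ and tris‑ether.

Step 13
Reactants: 22
Product: 23 2-bromo-3,5-bis(methoxymethoxy)phenol
Conditions: NBS (1.0 equiv), CH2Cl2, −78 → −20 °C
Reagents that add atoms: N-bromosuccinimide, O=C1CCC(=O)N1Br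
Why: Electrophilic aromatic bromination ortho to the free hydroxyl; the position between the two MOM ethers is the competing site and that isomer is removed.

Step 14
Reactants: 23
Product: 24 [2-bromo-3,5-bis(methoxymethoxy)phenoxy]trimethylsilane
Conditions: HMDS, THF, 70 °C; concentrate
Reagents that add atoms: hexamethyldisilazane, C[Si](C)(C)N[Si](C)(C)C
Why: O‑Silylation of the phenol, with ammonia as the only by‑product, places silicon where the following 1,3‑shift needs it.

Step 15
Reactants: 24
Product: 26 3,5-bis(methoxymethoxy)-2-(trimethylsilyl)phenyl trifluoromethanesulfonate, via lithium phenoxide 25 (not isolated)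
Conditions: n-BuLi, THF, −100 → −78 °C; then Tf2O, −100 → −78 °C
Reagents that add atoms: trifluoromethanesulfonic anhydride, O=S(=O)(OS(=O)(=O)C(F)(F)F)C(F)(F)F
Why: Bromine–lithium exchange triggers the 1,3 shift of silicon from oxygen to carbon (retro‑Brook rearrangement) and the resulting phenoxide is triflated in the same flask, which fixes SiMe3 and OTf on adjacent carbons next to one MOM ether.

Step 16
Reactants: 20; 26
Product: 30 tricyclic 5,7-bis(methoxymethoxy)chroman-4-one fused through C4 (ether oxygen) and C5 (carbonyl C1′) to the (1S,4S,5S,9R)-4,11,11-trimethyl-8-methylidenebicyclo[7.2.0]undecane core, via sodium alkoxide 27 (not isolated), via aryne 28 (not isolated), via aryl anion 29 (not isolated)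
Conditions: NaH (1.05 equiv), THF, −20 °C; then 26 (1.5 equiv), CsF (3 equiv), 18-crown-6 (3 equiv), THF, −20 °C → rt
Reagents that add atoms: none
Why: Proposed new method: NaH turns the C4 tertiary alcohol into the sodium alkoxide 27, fluoride strips the silyl group from 26 to release the aryne 28, and the alkoxide adds to the aryne carbon remote from the flanking MOM ether, which leaves the aryl anion 29 on the carbon next to that ether, where the C–O dipole stabilises it. The anion then attacks the C5 ester carbonyl and expels methoxide, an intramolecular acyl substitution that closes the pyranone ring in the 6‑exo‑trig mode and forms the aryl–C1′ bond. The closest known reactions are the fluoride‑induced annulation of salicylate esters with arynes to xanthones (O‑addition, then acylation by the aryl anion) and the addition of tert‑butoxide to arynes; what is new is a hindered aliphatic β‑hydroxy ester alkoxide as the oxygen partner. No stereocentre is created: C4 reacts at oxygen with retention and C5 stays as it is provided the aryl anion acylates faster than it abstracts H‑5. Two selectivities are needed: the regiochemistry of O‑addition, which the distortion of the aryne by the neighbouring alkoxy group secures and which gives the 1,3,5‑oxygen pattern of the target, and annulation ahead of retro‑aldol opening of the nine‑membered ring, for which the nucleophile is an ester aldolate (a poorer leaving enolate than that of a ketone), held as a sodium chelate and kept cold while the aryne is generated.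

Step 17
Reactants: 30
Product: 31 C1′ tertiary alcohol of 30 (1′-hydroxy-1′-phenyl; mixture at C1′)
Conditions: PhLi (3 equiv), CeCl3 (anhydrous, 3.2 equiv), THF, −78 °C; then 30, −78 → −40 °C
Reagents that add atoms: phenyllithium, [Li]c1ccccc1
Why: 1,2‑Addition of the organocerium reagent PhCeCl2, which is nucleophilic but weakly basic, so the hindered aryl ketone should be attacked without enolisation at C5 or β‑elimination of the aryloxide; the new carbinol centre is erased in step 18.

Step 18
Reactants: 31
Product: 33 (1S,4S,5R,9R,1′R)-1′-phenylchroman with both phenols as MOM ethers, via diarylmethyl cation 32 (not isolated)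
Conditions: Et3SiH (10 equiv), BF3·OEt2 (1.5 equiv), CH2Cl2, −78 °C
Reagents that add atoms: none
Why: Ionic hydrogenation: BF3·OEt2 ionises the diarylcarbinol to cation 32, stabilised by three ring oxygens and the phenyl group; allylic strain with the phenyl group pushes the C5–C6 bond out of the plane of the cation and Et3SiH delivers hydride anti to that bond and to the C4 methyl group, so H‑1′ should come out cis to H‑5 and the phenyl group cis to the C4 methyl (1′R).

Step 19
Reactants: 33
Product: 34 (1S,4S,5R,9R,1′R)-5′,7′-dihydroxy-1′-phenylchroman (psidial A lacking both formyl groups)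
Conditions: HCl (3 M aq., 6 equiv), MeOH, 40 °C
Reagents that add atoms: none
Why: Acid hydrolysis of the two aryl MOM acetals; methanol traps the methoxymethyl cation as dimethoxymethane so that the electron‑rich ring is not alkylated, and dilute acid should leave the C8 alkene and the tertiary aryl ether intact.

Step 20
Reactants: 34
Product: 36 psidial A, via bis-iminium salt 35 (not isolated)
Conditions: POCl3 (4 equiv), DMF (8 equiv), MeCN, 0 °C → rt; then H2O, 50 °C
Reagents that add atoms: N,N-dimethylformamide, CN(C)C=O; water, O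
Why: Vilsmeier–Haack formylation, twice: with both hydroxyls free the phloroglucinol‑type ring is nucleophilic enough for two formylations at room temperature, only two ring positions are open, and the unactivated C8 alkene does not react with the chloroiminium reagent under these conditions.

**Compound list**

1 | cyclohex-2-en-1-one | O=C1C=CCCC1 | starting material
2 | isobutene | C=C(C)C | starting material
3 | (1S,6S)-7,7-dimethylbicyclo[4.2.0]octan-2-one | O=C1CCC[C@H]2[C@@H]1CC2(C)C | intermediate
4 | lithium (1S,6S)-7,7-dimethylbicyclo[4.2.0]oct-2-en-2-olate | [Li+].[O-]C1=CCC[C@H]2[C@@H]1CC2(C)C | intermediate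
5 | [(1S,6S)-7,7-dimethylbicyclo[4.2.0]oct-2-en-2-yl]oxy(trimethyl)silane | C[Si](C)(C)OC1=CCC[C@H]2[C@@H]1CC2(C)C | intermediate
6 | silyloxy ozonide of 5 (1,2,4-trioxolane across former C2–C3) | C[Si](C)(C)OC12OC(OO1)CC[C@H]1[C@@H]2CC1(C)C | intermediate
7 | (1S,2S)-3,3-dimethyl-2-(3-oxopropyl)cyclobutane-1-carboxylic acid | O=CCC[C@H]1[C@@H](C(=O)O)CC1(C)C | intermediate
8 | (1S,2S)-2-(but-3-en-1-yl)-3,3-dimethylcyclobutane-1-carboxylic acid | C=CCC[C@H]1[C@@H](C(=O)O)CC1(C)C | intermediate
9 | methyl 4-bromobutanoate | COC(=O)CCCBr | starting material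
10 | (4-methoxy-4-oxobutyl)zinc bromide | COC(=O)CCC[Zn]Br | intermediate
11 | (1S,2S)-2-(but-3-en-1-yl)-3,3-dimethylcyclobutane-1-carbonyl chloride | C=CCC[C@H]1[C@@H](C(=O)Cl)CC1(C)C | intermediate
12 | methyl 5-[(1S,2S)-2-(but-3-en-1-yl)-3,3-dimethylcyclobutyl]-5-oxopentanoate | C=CCC[C@H]1[C@@H](C(=O)CCCC(=O)OC)CC1(C)C | intermediate
13 | methyl 5-[(1R,2S)-2-(but-3-en-1-yl)-3,3-dimethylcyclobutyl]-5-oxopentanoate | C=CCC[C@H]1[C@H](C(=O)CCCC(=O)OC)CC1(C)C | intermediate
14 | methyl 5-[(1R,2S)-2-(but-3-en-1-yl)-3,3-dimethylcyclobutyl]hex-5-enoate | C=CCC[C@H]1[C@H](C(=C)CCCC(=O)OC)CC1(C)C | intermediate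
15 | lithium ester enolate of 14 | [Li+].C=CCC[C@H]1[C@H](C(=C)CCC=C(OC)[O-])CC1(C)C | intermediate
16 | trimethylsilyl ketene acetal of 14 | C=CCC[C@H]1[C@H](C(=C)CCC=C(OC)O[Si](C)(C)C)CC1(C)C | intermediate
17 | methyl 2-bromo-5-[(1R,2S)-2-(but-3-en-1-yl)-3,3-dimethylcyclobutyl]hex-5-enoate | C=CCC[C@H]1[C@H](C(=C)CCC(Br)C(=O)OC)CC1(C)C | intermediate
18 | methyl 2-bromo-5-[(1R,2S)-3,3-dimethyl-2-(3-oxobutyl)cyclobutyl]hex-5-enoate | CC(=O)CC[C@H]1[C@H](C(=C)CCC(Br)C(=O)OC)CC1(C)C | intermediate
19 | samarium (diiodo) ester enolate of 18 | CC(=O)CC[C@H]1[C@H](C(=C)CCC=C(OC)O[Sm](I)I)CC1(C)C | intermediate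
20 | methyl (1S,4S,5S,9R)-4-hydroxy-4,11,11-trimethyl-8-methylidenebicyclo[7.2.0]undecane-5-carboxylate | C=C1CC[C@H](C(=O)OC)[C@@](C)(O)CC[C@H]2[C@H]1CC2(C)C | intermediate
21 | phloroglucinol | Oc1cc(O)cc(O)c1 | starting material
22 | 3,5-bis(methoxymethoxy)phenol | COCOc1cc(O)cc(OCOC)c1 | intermediate
23 | 2-bromo-3,5-bis(methoxymethoxy)phenol | COCOc1cc(O)c(Br)c(OCOC)c1 | intermediate
24 | [2-bromo-3,5-bis(methoxymethoxy)phenoxy]trimethylsilane | COCOc1cc(O[Si](C)(C)C)c(Br)c(OCOC)c1 | intermediate
25 | lithium 3,5-bis(methoxymethoxy)-2-(trimethylsilyl)phenoxide | [Li+].COCOc1cc([O-])c([Si](C)(C)C)c(OCOC)c1 | intermediate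
26 | 3,5-bis(methoxymethoxy)-2-(trimethylsilyl)phenyl trifluoromethanesulfonate | COCOc1cc(OS(=O)(=O)C(F)(F)F)c([Si](C)(C)C)c(OCOC)c1 | intermediate
27 | sodium alkoxide of 20 | [Na+].C=C1CC[C@H](C(=O)OC)[C@@](C)([O-])CC[C@H]2[C@H]1CC2(C)C | intermediate
28 | 3,5-bis(methoxymethoxy)benzyne | COCOC1=CC(OCOC)=CC#C1 | intermediate
29 | sodium aryl anion of the C4 3,5-bis(methoxymethoxy)phenyl ether of 20 | [Na+].C=C1CC[C@H](C(=O)OC)[C@@](C)(Oc3cc(OCOC)cc(OCOC)[c-]3)CC[C@H]2[C@H]1CC2(C)C | intermediate
30 | tricyclic 5,7-bis(methoxymethoxy)chroman-4-one, (1S,4S,5S,9R) | C=C1CC[C@@H]2C(=O)c3c(OCOC)cc(OCOC)cc3O[C@@]2(C)CC[C@H]2[C@H]1CC2(C)C | intermediate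
31 | C1′ tertiary alcohol (1′-hydroxy-1′-phenyl) of 30 | C=C1CC[C@@H]2C(O)(c3ccccc3)c3c(OCOC)cc(OCOC)cc3O[C@@]2(C)CC[C@H]2[C@H]1CC2(C)C | intermediate
32 | C1′ diarylmethyl cation (hydroxytrifluoroborate) | C=C1CC[C@@H]2[C+](c3ccccc3)c3c(OCOC)cc(OCOC)cc3O[C@@]2(C)CC[C@H]2[C@H]1CC2(C)C.O[B-](F)(F)F | intermediate
33 | (1S,4S,5R,9R,1′R)-1′-phenylchroman bis(methoxymethyl) ether | C=C1CC[C@@H]2[C@H](c3ccccc3)c3c(OCOC)cc(OCOC)cc3O[C@@]2(C)CC[C@H]2[C@H]1CC2(C)C | intermediate
34 | (1S,4S,5R,9R,1′R)-5′,7′-dihydroxy-1′-phenylchroman | C=C1CC[C@@H]2[C@H](c3ccccc3)c3c(O)cc(O)cc3O[C@@]2(C)CC[C@H]2[C@H]1CC2(C)C | intermediate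
35 | bis(dimethyliminium) dichloride of 34 at the two free ring positions | C=C1CC[C@@H]2[C@H](c3ccccc3)c3c(O)c(C=[N+](C)C)c(O)c(C=[N+](C)C)c3O[C@@]2(C)CC[C@H]2[C@H]1CC2(C)C.[Cl-].[Cl-] | intermediate
36 | psidial A | C=C1CC[C@@H]2[C@H](c3ccccc3)c3c(O)c(C=O)c(O)c(C=O)c3O[C@@]2(C)CC[C@H]2[C@H]1CC2(C)C | target

**Step count**

Total: 20 steps. Longest linear sequence: 15 steps (steps 1–4, 6–11, 16–20).

**Steps most likely to fail**

1. Step 16 (Proposed new method). What may go wrong: retro‑aldol opening of the sodium aldolate before the aryne is captured; slow addition of the hindered alkoxide, so that the aryne is consumed by other nucleophiles; and proton transfer from C5 to the aryl anion in place of acyl substitution, followed by loss of aryloxide. Fallback, from 20 back to 30, by known reactions only: LiAlH4 (THF, 0 °C) reduces the ester to the diol F1, after which no aldolate can form. TBSCl and imidazole silylate only the primary hydroxyl to give the silyl ether F2. F2, NaH and the aryne precursor 26 with CsF in MeCN/THF give the tertiary 3,5‑bis(methoxymethoxy)phenyl ether F3; this is alkoxide addition to an aryne of the tert‑butoxide/benzyne type, with the solvent as proton source. TBAF frees the primary alcohol F4. TEMPO with PhI(OAc)2 in aqueous MeCN oxidises it to the acid F5. Intramolecular Friedel–Crafts acylation of the electron‑rich ring through the mixed trifluoroacetic anhydride (TFAA, 2,6‑di‑tert‑butyl‑4‑methylpyridine, CH2Cl2, 0 °C) closes the pyranone to 30.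

2. Step 11. What may go wrong: intermolecular coupling or simple reduction of the bromide in place of nine‑membered ring closure, and poor facial selectivity at C4/C5 relative to the remote cyclobutane (up to four diastereomers). If only C5 is wrong, it can be equilibrated later, at the chromanone 30, where it is α to the ketone.

3. Step 18. What may go wrong: loss of H‑5 from the diarylmethyl cation to give the chromene, which would erase C5 on re‑protonation; capture of the cation by the C8 alkene; reductive cleavage of a MOM acetal; and hydride delivery to the other face. Fallback, from 31 back to 33, without a cation: KHMDS and methyl chlorooxalate (THF, −78 °C) convert 31 into the tertiary methyl oxalate F6. Bu3SnH with AIBN in toluene at 90 °C then cleaves the C–O bond homolytically (tin hydride deoxygenation of a tertiary alcohol through its oxalate ester); the planar diarylmethyl radical should take hydrogen on the same open face.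

**Further compounds**

F1 | step 16 | (1S,4S,5R,9R)-5-(hydroxymethyl)-4,11,11-trimethyl-8-methylidenebicyclo[7.2.0]undecan-4-ol | C=C1CC[C@H](CO)[C@@](C)(O)CC[C@H]2[C@H]1CC2(C)C
F2 | step 16 | primary tert-butyldimethylsilyl ether of F1 | C=C1CC[C@H](CO[Si](C)(C)C(C)(C)C)[C@@](C)(O)CC[C@H]2[C@H]1CC2(C)C
F3 | step 16 | C4 3,5-bis(methoxymethoxy)phenyl ether of F2 | C=C1CC[C@H](CO[Si](C)(C)C(C)(C)C)[C@@](C)(Oc3cc(OCOC)cc(OCOC)c3)CC[C@H]2[C@H]1CC2(C)C
F4 | step 16 | primary alcohol from F3 | C=C1CC[C@H](CO)[C@@](C)(Oc3cc(OCOC)cc(OCOC)c3)CC[C@H]2[C@H]1CC2(C)C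
F5 | step 16 | (1S,4S,5S,9R)-4-[3,5-bis(methoxymethoxy)phenoxy]-4,11,11-trimethyl-8-methylidenebicyclo[7.2.0]undecane-5-carboxylic acid | C=C1CC[C@H](C(=O)O)[C@@](C)(Oc3cc(OCOC)cc(OCOC)c3)CC[C@H]2[C@H]1CC2(C)C
F6 | step 18 | C1′ methyl oxalate ester of 31 | C=C1CC[C@@H]2C(OC(=O)C(=O)OC)(c3ccccc3)c3c(OCOC)cc(OCOC)cc3O[C@@]2(C)CC[C@H]2[C@H]1CC2(C)C
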